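**Strategy**

Everything rests on a late sp2–sp2 disconnection between C3 of the cyclopenta[c]pyridine ring and C1′ of the dienyl chain. C3 lies α to the ring nitrogen N2 and para to C7a, which carries the C7 ketone, so a C3–Cl bond is the most electron-poor site of the pyridine ring and should add Pd(0) under very mild conditions. A room-temperature Suzuki–Miyaura coupling therefore unites, in the last step, the complete and unprotected chloro core (C5 and C6 quaternary centres in place) with the (1E,3E,5S)-dienyl pinacol boronate. The core arises from a lithium-bridged intramolecular aldol of a chiral dioxolanone enolate onto a 1,2-diketone.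

Key step: step 11

Remark: positions follow cyclopenta[c]pyridine numbering (C1, N2, C3, C4, C4a, C5, C6, C7, C7a), primed numbers denote the dienyl chain, and the enantiomer of the catalyst that gives the (S)-alcohol is used in step 2.

**Route**

Step 1
Reactants: 1 5-bromo-2-chloropyridine; 2 dimethyl oxalate
Product: 4 methyl 2-(5-bromo-2-chloropyridin-4-yl)-2-oxoacetate, via 5-bromo-2-chloro-4-lithiopyridine 3 (not isolated)
Conditions: LDA (1.05 equiv), THF, −78 °C, 30 min; cannulation into 2 (3 equiv), THF, −78 °C; aq. NH4Cl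
Reagents that add atoms: none
Why: Directed ortho-lithiation at C4, the most acidic C–H (flanked by bromine), followed by acylation of the aryllithium with an oxalate diester, inverse addition to excess oxalate preventing double addition.

Step 2
Reactants: 4 methyl 2-(5-bromo-2-chloropyridin-4-yl)-2-oxoacetate
Product: 5 methyl (2S)-2-(5-bromo-2-chloropyridin-4-yl)-2-hydroxyacetate
Conditions: RuCl(TsDPEN)(p-cymene) (1 mol %, whichever enantiomer leads to 5), HCO2H/Et3N (5:2), DMF, 0 °C → rt
Reagents that add atoms: none
Why: Noyori–Ikariya asymmetric transfer hydrogenation of an aryl α-keto ester, in which the catalyst sets the carbinol centre to give the (S)-alcohol.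

Step 3
Reactants: 5 methyl (2S)-2-(5-bromo-2-chloropyridin-4-yl)-2-hydroxyacetate
Product: 6 (2S)-2-(5-bromo-2-chloropyridin-4-yl)-2-hydroxyacetic acid
Conditions: LiOH·H2O (1.5 equiv), THF/H2O, 0 °C; then 1 M HCl to pH 2
Reagents that add atoms: lithium hydroxide [Li+].[OH-]
Why: Saponification of an activated α-hydroxy ester, kept cold and short so that neither α-epimerisation nor substitution of the C–Cl bond competes.

Step 4
Reactants: 6 (2S)-2-(5-bromo-2-chloropyridin-4-yl)-2-hydroxyacetic acid
Product: 7 (2S,5S)-5-(5-bromo-2-chloropyridin-4-yl)-2-tert-butyl-1,3-dioxolan-4-one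
Conditions: t-BuCHO (2 equiv), TfOH (cat.), pentane/CH2Cl2, reflux, Dean–Stark; crystallisation of the cis isomer
Reagents that add atoms: pivalaldehyde CC(C)(C)C=O
Why: Acid-catalysed acetalisation of an α-hydroxy acid (self-regeneration-of-stereocentres template), in which the new acetal centre C2 forms cis to the aryl group and stores the stereochemical information once C5 is planarised.

Step 5
Reactants: 7 (2S,5S)-5-(5-bromo-2-chloropyridin-4-yl)-2-tert-butyl-1,3-dioxolan-4-one; 8 propyne
Product: 9 (2S,5S)-2-tert-butyl-5-[2-chloro-5-(prop-1-yn-1-yl)pyridin-4-yl]-1,3-dioxolan-4-one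
Conditions: propyne (1 M in THF, 3 equiv), PdCl2(PPh3)2 (3 mol %), CuI (5 mol %), Et3N (3 equiv), THF, 25–40 °C, sealed vessel
Reagents that add atoms: none
Why: Sonogashira coupling, chemoselective for C–Br over C–Cl; any amine-induced epimerisation at dioxolanone C5 is inconsequential because C5 is planarised in step 7 and C2 is untouched.

Step 6
Reactants: 9 (2S,5S)-2-tert-butyl-5-[2-chloro-5-(prop-1-yn-1-yl)pyridin-4-yl]-1,3-dioxolan-4-one
Product: 10 (2S,5S)-2-tert-butyl-5-[2-chloro-5-(2-oxopropanoyl)pyridin-4-yl]-1,3-dioxolan-4-one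
Conditions: RuCl3·xH2O (2 mol %), NaIO4 (2.2 equiv), EtOAc/MeCN/H2O, 0 °C, short reaction time
Reagents that add atoms: sodium periodate [Na+].[O-]I(=O)(=O)=O
Why: Ruthenium tetroxide-catalysed oxidation of an internal aryl alkyne to the 1,2-diketone in a neutral to slightly acidic medium, which should spare the electron-poor pyridine and the acylal and avoid a premature aldol.

Step 7
Reactants: 10 (2S,5S)-2-tert-butyl-5-[2-chloro-5-(2-oxopropanoyl)pyridin-4-yl]-1,3-dioxolan-4-one
Product: 12 (2'S,5R,6S)-2'-tert-butyl-3-chloro-6-methyl-5',7-dioxo-6,7-dihydrospiro[cyclopenta[c]pyridine-5,4'-[1,3]dioxolan]-6-yl acetate, via lithium alkoxide 11 (not isolated)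
Conditions: LiHMDS (1.1 equiv), THF, −78 °C, 1 h; then Ac2O (3 equiv), −78 → 0 °C
Reagents that add atoms: acetic anhydride CC(=O)OC(C)=O
Why: Intramolecular aldol addition (5-exo-trig, enolate exocyclic) under self-regeneration of stereocentres: the C5 enolate attacks the C6 carbonyl anti to the tert-butyl group (sets C5), lithium bridging the enolate oxygen and the C6 carbonyl oxygen places the new C6–O cis to the lactone carbonyl and hence trans to the C5–O (sets C6), and in-situ acetylation of the tertiary alkoxide forestalls retro-aldol cleavage.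

Step 8
Reactants: 12 (2'S,5R,6S)-2'-tert-butyl-3-chloro-6-methyl-5',7-dioxo-6,7-dihydrospiro[cyclopenta[c]pyridine-5,4'-[1,3]dioxolan]-6-yl acetate
Product: 14 methyl (5R,6S)-6-acetoxy-3-chloro-5-hydroxy-6-methyl-7-oxo-6,7-dihydro-5H-cyclopenta[c]pyridine-5-carboxylate, via hydroxy acid 13 (not isolated)
Conditions: TFA/H2O (9:1), 40 °C; concentration; then TMSCHN2 (2 M in hexanes), PhMe/MeOH (4:1), 0 °C
Reagents that add atoms: water O; (trimethylsilyl)diazomethane C[Si](C)(C)C=[N+]=[N-]
Why: Aqueous-acid hydrolysis of the acylal releases the tertiary α-hydroxy acid while the hindered acetate on the cation-destabilised C6 should survive, and neutral diazoalkane esterification then gives the methyl ester without exposing the β-hydroxy ketone to base; no stereocentre is touched.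

Step 9
Reactants: 15 (S)-2-methylbutan-1-ol; 16 2-(triphenylphosphoranylidene)propanal
Product: 18 (2E,4S)-2,4-dimethylhex-2-enal, via (S)-2-methylbutanal 17 (not isolated)
Conditions: TEMPO (10 mol %), PhI(OAc)2 (1.1 equiv), CH2Cl2, 0 °C → rt; then 16 (1.2 equiv), toluene, 80 °C
Reagents that add atoms: none
Why: Base-free TEMPO/iodine(III) oxidation gives the configurationally labile α-branched aldehyde, which is trapped in situ by Wittig olefination with a stabilised formyl ylide to give the (E)-trisubstituted enal without touching the C4 stereocentre.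

Step 10
Reactants: 18 (2E,4S)-2,4-dimethylhex-2-enal; 19 2-(dichloromethyl)-4,4,5,5-tetramethyl-1,3,2-dioxaborolane
Product: 20 2-[(1E,3E,5S)-3,5-dimethylhepta-1,3-dien-1-yl]-4,4,5,5-tetramethyl-1,3,2-dioxaborolane
Conditions: CrCl2 (8 equiv), LiI (4 equiv), THF, rt
Reagents that add atoms: none
Why: Takai–Utimoto-type chromium(II) olefination with a gem-dihalomethylboronate gives the (E)-alkenylboronate under non-basic conditions, so the existing (E)-alkene and the allylic stereocentre are preserved.

Step 11
Reactants: 14 methyl (5R,6S)-6-acetoxy-3-chloro-5-hydroxy-6-methyl-7-oxo-6,7-dihydro-5H-cyclopenta[c]pyridine-5-carboxylate; 20 2-[(1E,3E,5S)-3,5-dimethylhepta-1,3-dien-1-yl]-4,4,5,5-tetramethyl-1,3,2-dioxaborolane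
Product: 21 methyl (5R,6S)-6-acetoxy-3-[(1E,3E,5S)-3,5-dimethylhepta-1,3-dien-1-yl]-5-hydroxy-6-methyl-7-oxo-6,7-dihydro-5H-cyclopenta[c]pyridine-5-carboxylate
Conditions: 20 (1.3 equiv), XPhos Pd G3 (5 mol %), K3PO4 (0.5 M aq., 2 equiv), THF, 25 °C, degassed, short reaction time
Reagents that add atoms: none
Why: Suzuki–Miyaura cross-coupling: Pd(0) inserts into the C3–Cl bond, which is activated by N2 (α) and by the C7 ketone through C7a (para), the base-activated boronate transfers the dienyl group with retention of the C1′=C2′ geometry, and reductive elimination forms the C3–C1′ bond. The closest known reaction type is the alkenylation of electron-poor 2-chloropyridines with alkenyl pinacol boronates using dialkylbiarylphosphine palladacycle precatalysts. No ring is closed and no stereocentre is created; the 1′E,3′E geometry and C5′ are carried in unchanged from 20, and C5 and C6 are not touched. The selectivity needed is chemoselectivity for C–Cl over the methyl ester, the tertiary acetate and the retro-aldol-prone C5-hydroxy/C7-ketone array, which the fast precatalyst, room temperature, short reaction time and weak biphasic base should secure; there is only one carbon–halogen bond, so no site selectivity is required.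

**Compound list**

1 | 5-bromo-2-chloropyridine | Clc1ccc(Br)cn1 | starting material
2 | dimethyl oxalate | COC(=O)C(=O)OC | starting material
3 | 5-bromo-2-chloro-4-lithiopyridine | [Li]c1cc(Cl)ncc1Br | intermediate (not isolated)
4 | methyl 2-(5-bromo-2-chloropyridin-4-yl)-2-oxoacetate | COC(=O)C(=O)c1cc(Cl)ncc1Br | intermediate
5 | methyl (2S)-2-(5-bromo-2-chloropyridin-4-yl)-2-hydroxyacetate | Brc1cnc(Cl)cc1[C@H](O)C(=O)OC | intermediate
6 | (2S)-2-(5-bromo-2-chloropyridin-4-yl)-2-hydroxyacetic acid | Brc1cnc(Cl)cc1[C@H](O)C(=O)O | intermediate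
7 | (2S,5S)-5-(5-bromo-2-chloropyridin-4-yl)-2-tert-butyl-1,3-dioxolan-4-one | Brc1cnc(Cl)cc1[C@@H]1O[C@H](C(C)(C)C)OC1=O | intermediate
8 | propyne | CC#C | starting material
9 | (2S,5S)-2-tert-butyl-5-[2-chloro-5-(prop-1-yn-1-yl)pyridin-4-yl]-1,3-dioxolan-4-one | CC#Cc1cnc(Cl)cc1[C@@H]1O[C@H](C(C)(C)C)OC1=O | intermediate
10 | (2S,5S)-2-tert-butyl-5-[2-chloro-5-(2-oxopropanoyl)pyridin-4-yl]-1,3-dioxolan-4-one | CC(=O)C(=O)c1cnc(Cl)cc1[C@@H]1O[C@H](C(C)(C)C)OC1=O | intermediate
11 | lithium (2'S,5R,6S)-2'-tert-butyl-3-chloro-6-methyl-5',7-dioxo-6,7-dihydrospiro[cyclopenta[c]pyridine-5,4'-[1,3]dioxolan]-6-olate | Clc1cc2c(cn1)C(=O)[C@@](C)(O[Li])[C@@]2(O3)C(=O)O[C@H]3C(C)(C)C | intermediate (not isolated)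
12 | (2'S,5R,6S)-2'-tert-butyl-3-chloro-6-methyl-5',7-dioxo-6,7-dihydrospiro[cyclopenta[c]pyridine-5,4'-[1,3]dioxolan]-6-yl acetate | Clc1cc2c(cn1)C(=O)[C@@](C)(OC(C)=O)[C@@]2(O3)C(=O)O[C@H]3C(C)(C)C | intermediate
13 | (5R,6S)-6-acetoxy-3-chloro-5-hydroxy-6-methyl-7-oxo-6,7-dihydro-5H-cyclopenta[c]pyridine-5-carboxylic acid | Clc1cc2c(cn1)C(=O)[C@@](C)(OC(C)=O)[C@@]2(O)C(=O)O | intermediate (not isolated)
14 | methyl (5R,6S)-6-acetoxy-3-chloro-5-hydroxy-6-methyl-7-oxo-6,7-dihydro-5H-cyclopenta[c]pyridine-5-carboxylate | Clc1cc2c(cn1)C(=O)[C@@](C)(OC(C)=O)[C@@]2(O)C(=O)OC | intermediate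
15 | (S)-2-methylbutan-1-ol | CC[C@H](C)CO | starting material
16 | 2-(triphenylphosphoranylidene)propanal | CC(C=O)=P(c1ccccc1)(c1ccccc1)c1ccccc1 | starting material
17 | (S)-2-methylbutanal | CC[C@H](C)C=O | intermediate (not isolated)
18 | (2E,4S)-2,4-dimethylhex-2-enal | CC[C@H](C)/C=C(\C)C=O | intermediate
19 | 2-(dichloromethyl)-4,4,5,5-tetramethyl-1,3,2-dioxaborolane | ClC(Cl)B1OC(C)(C)C(C)(C)O1 | starting material
20 | 2-[(1E,3E,5S)-3,5-dimethylhepta-1,3-dien-1-yl]-4,4,5,5-tetramethyl-1,3,2-dioxaborolane | CC[C@H](C)/C=C(C)/C=C/B1OC(C)(C)C(C)(C)O1 | intermediate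
21 | methyl (5R,6S)-6-acetoxy-3-[(1E,3E,5S)-3,5-dimethylhepta-1,3-dien-1-yl]-5-hydroxy-6-methyl-7-oxo-6,7-dihydro-5H-cyclopenta[c]pyridine-5-carboxylate | CC[C@H](C)/C=C(C)/C=C/c1cc2c(cn1)C(=O)[C@@](C)(OC(C)=O)[C@@]2(O)C(=O)OC | target

**Step count**

Total step count: 11. Longest linear sequence: 9 (steps 1–8 and 11).

**Steps most likely to fail**

1. Step 7. The base may deprotonate the acetyl methyl group instead of C5, or the closure may run through an open, non-bridged transition state with poor facial selectivity at C6; the tertiary alkoxide may also revert by retro-aldol before it is acetylated. The fallback sets out from 7 and comes back at 12; it forms the C5–C6 bond first and closes the ring at C6–C7. The enolate of 7 (LiHMDS, THF, −78 °C) is added to acetaldehyde anti to the tert-butyl group to give the carbinol F1 (mixture at the carbinol carbon). Dess–Martin oxidation gives the methyl ketone F2. Palladium-catalysed formylation of the C–Br bond (Pd(OAc)2, di(1-adamantyl)-n-butylphosphine, CO/H2, TMEDA, toluene, 100 °C) gives the aldehyde F3. An N-heterocyclic-carbene-catalysed intramolecular crossed benzoin reaction (triazolium precatalyst, Et3N, CH2Cl2) should then close the ring to the tertiary ketol F4; the acetyl carbonyl is expected to react in the conformation anti to the C5–O bond (dipole minimisation), which leads to the same C6 configuration. Acetylation (Ac2O, DMAP) returns 12.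

2. Step 8. Hydrolysis of the hindered acylal may be slow, and the tertiary acetate may be lost competitively under the acidic conditions. The fallback sets out from 12 and comes back at 14; it accepts loss of the acetate. Exhaustive acidic methanolysis (HCl from acetyl chloride in MeOH, 50 °C) should cleave the acetal, form the methyl ester and remove the acetate, giving the diol ester F5. The C6 hydroxyl (an α-ketol hydroxyl next to a methyl group) is then acetylated site-selectively (Ac2O, DMAP, CH2Cl2, 0 °C); the C5 hydroxyl is more hindered (aryl, ester and quaternary C6 neighbours) and hydrogen-bonded to its own ester. This returns 14.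

3. Step 11. The aqueous base needed for transmetalation may trigger retro-aldol opening and re-closure of the C5–C6 bond (epimerisation), cleave the acetate, or protodeboronate the dienyl boronate. The fallback sets out from 18 (with 14) and comes back at 21; it replaces the boron nucleophile by a tin nucleophile so that no base is needed. A chromium(II)-mediated Takai-type olefination of 18 with tributyl(dibromomethyl)stannane (CrCl2, LiI, THF/DMF, rt) should give the dienylstannane F6. F6 is coupled with 14 in a neutral Stille reaction (Pd2(dba)3, AsPh3, NMP, 50 °C) to give 21.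

**Further compounds**

F1 | step 7 | (2S,5R)-5-(5-bromo-2-chloropyridin-4-yl)-2-tert-butyl-5-(1-hydroxyethyl)-1,3-dioxolan-4-one | Brc1cnc(Cl)cc1[C@]1(C(C)O)O[C@H](C(C)(C)C)OC1=O
F2 | step 7 | (2S,5R)-5-acetyl-5-(5-bromo-2-chloropyridin-4-yl)-2-tert-butyl-1,3-dioxolan-4-one | Brc1cnc(Cl)cc1[C@]1(C(C)=O)O[C@H](C(C)(C)C)OC1=O
F3 | step 7 | 4-[(2S,4R)-4-acetyl-2-tert-butyl-5-oxo-1,3-dioxolan-4-yl]-6-chloropyridine-3-carbaldehyde | O=Cc1cnc(Cl)cc1[C@]1(C(C)=O)O[C@H](C(C)(C)C)OC1=O
F4 | step 7 | (2'S,5R,6S)-2'-tert-butyl-3-chloro-6-hydroxy-6-methylspiro[cyclopenta[c]pyridine-5,4'-[1,3]dioxolane]-5',7(6H)-dione | Clc1cc2c(cn1)C(=O)[C@@](C)(O)[C@@]2(O3)C(=O)O[C@H]3C(C)(C)C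
F5 | step 8 | methyl (5R,6S)-3-chloro-5,6-dihydroxy-6-methyl-7-oxo-6,7-dihydro-5H-cyclopenta[c]pyridine-5-carboxylate | Clc1cc2c(cn1)C(=O)[C@@](C)(O)[C@@]2(O)C(=O)OC
F6 | step 11 | tributyl[(1E,3E,5S)-3,5-dimethylhepta-1,3-dien-1-yl]stannane | CC[C@H](C)/C=C(C)/C=C/[Sn](CCCC)(CCCC)CCCC
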